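**Retrosynthetic overview**

1. The target has an epoxycyclohexenone ring A with (1S,5R,6R) configuration (hydroxyl anti to the oxirane, ring B) and a 2-amino-3-hydroxycyclopentenone ring C. The last bond made is C2'–C3' of the triene, by Stille coupling of vinylstannane 16 with bromodienamide 24.
2. Ring C (key step): ring contraction of the six-membered N-acyl lactam 23 by an anionic 1,2-acyl shift from N to C, which leaves the amide bond in place.
3. The enamide C–N bond on ring A comes from CuI-catalysed amidation of α-iodoenone 13 with primary amide 6; the alkyne is turned into the (E)-vinylstannane by hydrostannation.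
4. Ring B and all three ring stereocentres are set in one desymmetrising, amine-catalysed epoxidation of the prochiral quinol silyl ether 11 (from 1,4-benzoquinone and lithium (trimethylsilyl)acetylide).
5. Amide 6 comes from (S)-3-bromo-2-methylpropan-1-ol (coupling with PrMgCl, oxidation/Wittig, aminolysis). Ring order: A (bought as benzoquinone), B (step 5), C (step 13).

Assumption: the quinine-derived amine salt is taken to give the (1S,6R) epoxide in step 5; if the first run shows the opposite sense, the quinidine-derived pseudoenantiomer is used under the same conditions.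

**Route**

Step 1
Reactants: 1 (S)-3-bromo-2-methylpropan-1-ol; 2 propylmagnesium chloride
Product: 3 (R)-2-methylhexan-1-ol
Conditions: 2 (3 equiv), Li2CuCl4 (5 mol%), THF, −20 °C to rt; aq. NH4Cl
Reagents that add atoms: none
Why: Kochi-type copper-catalysed sp3–sp3 coupling of the primary bromide (hydroxyl carried as its magnesium alkoxide) with the Grignard reagent; no bond at the stereocentre is touched, so the bought (S) centre becomes the (R) centre of the acyl chain only through the change in substituent priorities.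

Step 2
Reactants: 3 (R)-2-methylhexan-1-ol
Product: 5 ethyl (2E,4R)-2,4-dimethyloct-2-enoate, via (R)-2-methylhexanal 4 (not isolated)
Conditions: 2,2,6,6-tetramethylpiperidine-1-oxyl (10 mol%), PhI(OAc)2 (1.1 equiv), CH2Cl2, rt; then Ph3P=C(CH3)CO2Et (1.5 equiv), 40 °C
Reagents that add atoms: ethyl 2-(triphenyl-λ5-phosphanylidene)propanoate, CCOC(=O)C(C)=P(c1ccccc1)(c1ccccc1)c1ccccc1
Why: Mild oxoammonium oxidation followed in the same pot by Wittig olefination with the stabilised ylide gives the (E)-trisubstituted enoate before the α-stereocentre of the aldehyde can enolise.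

Step 3
Reactants: 5 ethyl (2E,4R)-2,4-dimethyloct-2-enoate
Product: 6 (2E,4R)-2,4-dimethyloct-2-enamide
Conditions: AlMe3 (3 equiv), NH4Cl (3 equiv), toluene, 0 to 50 °C; aq. HCl work-up
Reagents that add atoms: ammonium chloride, [NH4+].[Cl-]
Why: Weinreb aluminium-amide aminolysis converts the hindered conjugated ester directly into the primary amide by attack at the carbonyl, leaving the alkene geometry and the γ-stereocentre untouched.

Step 4
Reactants: 7 ethynyltrimethylsilane; 8 1,4-benzoquinone
Product: 11 4-{[tert-butyl(dimethyl)silyl]oxy}-4-[(trimethylsilyl)ethynyl]cyclohexa-2,5-dien-1-one, via lithium (trimethylsilyl)acetylide 9 (not isolated), via lithium quinol alkoxide 10 (not isolated)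
Conditions: 7, BuLi, THF, −78 °C; added to 8 (1.2 equiv), THF, −78 °C; then t-BuMe2SiOTf, −78 to 0 °C
Reagents that add atoms: tert-butyldimethylsilyl trifluoromethanesulfonate, CC(C)(C)[Si](C)(C)OS(=O)(=O)C(F)(F)F
Why: 1,2-addition of the lithium acetylide to one carbonyl of the quinone at low temperature gives the p-quinol alkoxide, which is silylated in the flask; the product has a mirror plane through C1 and C4, so no stereocentre is set yet.

Step 5
Reactants: 11 4-{[tert-butyl(dimethyl)silyl]oxy}-4-[(trimethylsilyl)ethynyl]cyclohexa-2,5-dien-1-one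
Product: 12 (1S,5S,6R)-5-{[tert-butyl(dimethyl)silyl]oxy}-5-[(trimethylsilyl)ethynyl]-7-oxabicyclo[4.1.0]hept-3-en-2-one
Conditions: 9-amino-9-deoxy-epi-quinine (10 mol%), CF3CO2H (20 mol%), 50% aq. H2O2 (1.5 equiv), 1,4-dioxane, 30 °C, 48 h
Reagents that add atoms: hydrogen peroxide, OO
Why: Proposed new method: amine-salt (iminium/enamine) epoxidation with H2O2, known for simple 2-cyclohexenones, is used here to desymmetrise a prochiral 4,4-disubstituted cyclohexa-2,5-dienone; the primary amine condenses with C1=O, the quinuclidinium steers H2O2 to one β-carbon on the catalyst-fixed face and the enamine closes the oxirane, and because that face lies anti to the bulky silyloxy group (syn to the rod-like alkyne, the steric and Felkin-type preference) on only one of the two enantiotopic enones, that enone reacts (matched) and gives the anti epoxide as one enantiomer, setting C1, C6 and the now stereogenic C5 together, while attack on the other enone would have to come syn to the silyloxy group (mismatched, slow, its diastereomer is removed by chromatography) and the same mismatch holds back a second epoxidation; closest known reactions are the amine-catalysed asymmetric Weitz–Scheffer-type epoxidation of cyclic enones and the substrate-controlled epoxidation of 4-silyloxycyclohexenones trans to the silyloxy group.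

Step 6
Reactants: 12 (1S,5S,6R)-5-{[tert-butyl(dimethyl)silyl]oxy}-5-[(trimethylsilyl)ethynyl]-7-oxabicyclo[4.1.0]hept-3-en-2-one
Product: 13 (1S,5S,6R)-5-{[tert-butyl(dimethyl)silyl]oxy}-3-iodo-5-[(trimethylsilyl)ethynyl]-7-oxabicyclo[4.1.0]hept-3-en-2-one
Conditions: I2 (2 equiv), pyridine/CH2Cl2 (1:1), 0 °C to rt
Reagents that add atoms: iodine, II
Why: α-Iodination of the remaining enone by the pyridine addition–iodination–elimination sequence (Johnson protocol), which tolerates 4,4-disubstituted cyclohexenones; the epoxy ketone has no enolisable position, so the three stereocentres are untouched.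

Step 7
Reactants: 13 (1S,5S,6R)-5-{[tert-butyl(dimethyl)silyl]oxy}-3-iodo-5-[(trimethylsilyl)ethynyl]-7-oxabicyclo[4.1.0]hept-3-en-2-one; 6 (2E,4R)-2,4-dimethyloct-2-enamide
Product: 14 (2E,4R)-N-[(1S,5S,6R)-5-{[tert-butyl(dimethyl)silyl]oxy}-2-oxo-5-[(trimethylsilyl)ethynyl]-7-oxabicyclo[4.1.0]hept-3-en-3-yl]-2,4-dimethyloct-2-enamide
Conditions: 6 (1.2 equiv), CuI (10 mol%), N,N'-dimethylethane-1,2-diamine (20 mol%), K2CO3 (2 equiv), toluene, 60 °C
Reagents that add atoms: none
Why: Goldberg-type copper-catalysed N-vinylation of the primary amide with the α-iodoenone (a strongly activated vinyl iodide) forms the enamide C–N bond; the tertiary hydroxyl is still silylated, so the carbonate cannot trigger epoxide migration.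

Step 8
Reactants: 14 (2E,4R)-N-[(1S,5S,6R)-5-{[tert-butyl(dimethyl)silyl]oxy}-2-oxo-5-[(trimethylsilyl)ethynyl]-7-oxabicyclo[4.1.0]hept-3-en-3-yl]-2,4-dimethyloct-2-enamide
Product: 15 (2E,4R)-N-[(1S,5S,6R)-5-ethynyl-5-hydroxy-2-oxo-7-oxabicyclo[4.1.0]hept-3-en-3-yl]-2,4-dimethyloct-2-enamide
Conditions: Bu4NF (2.5 equiv), AcOH (2.5 equiv), THF, 0 °C to rt
Reagents that add atoms: none
Why: Fluoride cleaves both the tertiary O–Si bond and the alkynyl C–Si bond, and the acetic acid buffer keeps the freed tertiary alkoxide protonated so that the anti hydroxy epoxide does not undergo Payne rearrangement.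

Step 9
Reactants: 15 (2E,4R)-N-[(1S,5S,6R)-5-ethynyl-5-hydroxy-2-oxo-7-oxabicyclo[4.1.0]hept-3-en-3-yl]-2,4-dimethyloct-2-enamide
Product: 16 (2E,4R)-N-[(1S,5S,6R)-5-hydroxy-2-oxo-5-[(E)-2-(tributylstannyl)ethenyl]-7-oxabicyclo[4.1.0]hept-3-en-3-yl]-2,4-dimethyloct-2-enamide
Conditions: Bu3SnH (1.2 equiv, slow addition), Pd(PPh3)2Cl2 (2 mol%), THF, 0 °C
Reagents that add atoms: tributyltin hydride, CCCC[SnH](CCCC)CCCC
Why: Palladium-catalysed syn-hydrostannation of the terminal alkyne; the fully substituted propargylic carbon sends tin to the terminal carbon and gives the (E)-vinylstannane, while the push–pull α-amido enone is a poor acceptor for the palladium hydride at 0 °C.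

Step 10
Reactants: 17 glutaconaldehyde potassium salt
Product: 18 (2E,4E)-5-bromopenta-2,4-dienal
Conditions: PPh3 (1.1 equiv), Br2 (1.1 equiv), CH2Cl2, 0 °C; then 17, rt
Reagents that add atoms: bromine, BrBr
Why: The enolate oxygen of the vinylogous formate is activated as an oxyphosphonium salt by Ph3PBr2 and replaced by bromide through addition–elimination (deoxybromination), the conjugated dienal settling in the (2E,4E) geometry.

Step 11
Reactants: 18 (2E,4E)-5-bromopenta-2,4-dienal
Product: 19 (2E,4E)-5-bromopenta-2,4-dienoic acid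
Conditions: NaClO2, NaH2PO4, 2-methyl-2-butene, t-BuOH/H2O, rt
Reagents that add atoms: sodium chlorite, [Na+].[O-]Cl=O
Why: Pinnick oxidation converts the enal into the acid without touching the alkenyl bromide or the alkene geometry.

Step 12
Reactants: 19 (2E,4E)-5-bromopenta-2,4-dienoic acid; 20 piperidine-2,5-dione
Product: 23 1-[(2E,4E)-5-bromopenta-2,4-dienoyl]piperidine-2,5-dione, via acid chloride 21 (not isolated), via N-silyl lactam 22 (not isolated)
Conditions: 19, (COCl)2, DMF (cat.), CH2Cl2, 0 °C to rt, concentrate; 20, (Me3Si)2NH, Me3SiCl (cat.), MeCN, 60 °C, concentrate; combine in CH2Cl2, 0 °C to rt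
Reagents that add atoms: none
Why: Base-free N-acylation of the silylated lactam by the acid chloride (imide formation, silicon leaving as Me3SiCl) avoids enolising the keto lactam, which would otherwise be O-acylated or rearrange too early.

Step 13
Reactants: 23 1-[(2E,4E)-5-bromopenta-2,4-dienoyl]piperidine-2,5-dione
Product: 24 (2E,4E)-5-bromo-N-(2-hydroxy-5-oxocyclopent-1-en-1-yl)penta-2,4-dienamide
Conditions: LiN(SiMe3)2 (1.2 equiv), THF, −78 to 0 °C; then 1 M HCl to pH 3
Reagents that add atoms: none
Why: Proposed new method: the C6–H between the ketone and the imide nitrogen is the most acidic site, its enolate adds 3-exo-trig to the ring imide carbonyl C2 to give a 6-azabicyclo[3.1.0]hexan-1-olate, and cleavage of the C2–N bond expels the dienamide anion, so the ring acyl carbon moves from N to C6 (anionic 1,2-acyl shift, not pericyclic) and the six-membered lactam contracts to the 2-acylaminocyclopentane-1,3-dione, whose enolate (parent acid pKa about 4–5) is the thermodynamic sink; the aliphatic ring acyl is more electrophilic than the cross-conjugated exocyclic dienoyl group, which should therefore stay on nitrogen; closest known reactions are the base-induced N→C acyl migration of acyclic imides and the transannular rearrangement of activated diketopiperazines to pyrrolidine-2,4-diones.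

Step 14
Reactants: 16 (2E,4R)-N-[(1S,5S,6R)-5-hydroxy-2-oxo-5-[(E)-2-(tributylstannyl)ethenyl]-7-oxabicyclo[4.1.0]hept-3-en-3-yl]-2,4-dimethyloct-2-enamide; 24 (2E,4E)-5-bromo-N-(2-hydroxy-5-oxocyclopent-1-en-1-yl)penta-2,4-dienamide
Product: 25 (2E,4R)-N-[(1S,5R,6R)-5-hydroxy-5-{(1E,3E,5E)-7-[(2-hydroxy-5-oxocyclopent-1-en-1-yl)amino]-7-oxohepta-1,3,5-trien-1-yl}-2-oxo-7-oxabicyclo[4.1.0]hept-3-en-3-yl]-2,4-dimethyloct-2-enamide
Conditions: Pd(PhCN)2Cl2 (5 mol%), DMF, rt, dark
Reagents that add atoms: none
Why: Ligand-free Stille coupling of the (E)-vinylstannane with the (1E)-bromodiene joins C2' to C3' with retention of both geometries under neutral conditions that spare the free hydroxy epoxide and the acidic enol; this kind of union is established for related epoxyquinol trienes.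

**Compound list**

1 | (S)-3-bromo-2-methylpropan-1-ol | C[C@@H](CO)CBr | starting material
2 | propylmagnesium chloride | CCC[Mg]Cl | starting material
3 | (R)-2-methylhexan-1-ol | CCCC[C@@H](C)CO | intermediate
4 | (R)-2-methylhexanal | CCCC[C@@H](C)C=O | intermediate
5 | ethyl (2E,4R)-2,4-dimethyloct-2-enoate | CCCC[C@@H](C)/C=C(\C)C(=O)OCC | intermediate
6 | (2E,4R)-2,4-dimethyloct-2-enamide | CCCC[C@@H](C)/C=C(\C)C(N)=O | intermediate
7 | ethynyltrimethylsilane | C#C[Si](C)(C)C | starting material
8 | 1,4-benzoquinone | O=C1C=CC(=O)C=C1 | starting material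
9 | lithium (trimethylsilyl)acetylide | [Li+].[C-]#C[Si](C)(C)C | intermediate
10 | lithium 4-oxo-1-[(trimethylsilyl)ethynyl]cyclohexa-2,5-dien-1-olate | [Li+].[O-]C1(C#C[Si](C)(C)C)C=CC(=O)C=C1 | intermediate
11 | 4-{[tert-butyl(dimethyl)silyl]oxy}-4-[(trimethylsilyl)ethynyl]cyclohexa-2,5-dien-1-one | O=C1C=CC(O[Si](C)(C)C(C)(C)C)(C#C[Si](C)(C)C)C=C1 | intermediate
12 | (1S,5S,6R)-5-{[tert-butyl(dimethyl)silyl]oxy}-5-[(trimethylsilyl)ethynyl]-7-oxabicyclo[4.1.0]hept-3-en-2-one | C1=C[C@](O[Si](C)(C)C(C)(C)C)(C#C[Si](C)(C)C)[C@@H]2O[C@@H]2C1=O | intermediate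
13 | (1S,5S,6R)-5-{[tert-butyl(dimethyl)silyl]oxy}-3-iodo-5-[(trimethylsilyl)ethynyl]-7-oxabicyclo[4.1.0]hept-3-en-2-one | IC1=C[C@](O[Si](C)(C)C(C)(C)C)(C#C[Si](C)(C)C)[C@@H]2O[C@@H]2C1=O | intermediate
14 | (2E,4R)-N-[(1S,5S,6R)-5-{[tert-butyl(dimethyl)silyl]oxy}-2-oxo-5-[(trimethylsilyl)ethynyl]-7-oxabicyclo[4.1.0]hept-3-en-3-yl]-2,4-dimethyloct-2-enamide | CCCC[C@@H](C)/C=C(\C)C(=O)NC1=C[C@](O[Si](C)(C)C(C)(C)C)(C#C[Si](C)(C)C)[C@@H]2O[C@@H]2C1=O | intermediate
15 | (2E,4R)-N-[(1S,5S,6R)-5-ethynyl-5-hydroxy-2-oxo-7-oxabicyclo[4.1.0]hept-3-en-3-yl]-2,4-dimethyloct-2-enamide | CCCC[C@@H](C)/C=C(\C)C(=O)NC1=C[C@](O)(C#C)[C@@H]2O[C@@H]2C1=O | intermediate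
16 | (2E,4R)-N-[(1S,5S,6R)-5-hydroxy-2-oxo-5-[(E)-2-(tributylstannyl)ethenyl]-7-oxabicyclo[4.1.0]hept-3-en-3-yl]-2,4-dimethyloct-2-enamide | CCCC[C@@H](C)/C=C(\C)C(=O)NC1=C[C@](O)(/C=C/[Sn](CCCC)(CCCC)CCCC)[C@@H]2O[C@@H]2C1=O | intermediate
17 | glutaconaldehyde potassium salt (potassium (1E,3E)-5-oxopenta-1,3-dien-1-olate) | [K+].[O-]/C=C/C=C/C=O | starting material
18 | (2E,4E)-5-bromopenta-2,4-dienal | Br/C=C/C=C/C=O | intermediate
19 | (2E,4E)-5-bromopenta-2,4-dienoic acid | OC(=O)/C=C/C=C/Br | intermediate
20 | piperidine-2,5-dione | O=C1CCC(=O)CN1 | starting material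
21 | (2E,4E)-5-bromopenta-2,4-dienoyl chloride | ClC(=O)/C=C/C=C/Br | intermediate
22 | 1-(trimethylsilyl)piperidine-2,5-dione | C[Si](C)(C)N1CC(=O)CCC1=O | intermediate
23 | 1-[(2E,4E)-5-bromopenta-2,4-dienoyl]piperidine-2,5-dione | O=C1CCC(=O)CN1C(=O)/C=C/C=C/Br | intermediate
24 | (2E,4E)-5-bromo-N-(2-hydroxy-5-oxocyclopent-1-en-1-yl)penta-2,4-dienamide | Br/C=C/C=C/C(=O)NC1=C(O)CCC1=O | intermediate
25 | (2E,4R)-N-[(1S,5R,6R)-5-hydroxy-5-{(1E,3E,5E)-7-[(2-hydroxy-5-oxocyclopent-1-en-1-yl)amino]-7-oxohepta-1,3,5-trien-1-yl}-2-oxo-7-oxabicyclo[4.1.0]hept-3-en-3-yl]-2,4-dimethyloct-2-enamide | CCCC[C@@H](C)/C=C(\C)C(=O)NC1=C[C@](O)(/C=C/C=C/C=C/C(=O)NC2=C(O)CCC2=O)[C@@H]2O[C@@H]2C1=O | target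

**Step count and risks**

Total: 14 steps. Longest linear sequence: 7 steps (8 → 11 → 12 → 13 → 14 → 15 → 16 → 25; the branch from 1 through 6 is equally long).

The three steps most likely to fail:

Step 5 (proposed new desymmetrising epoxidation). The cross-conjugated dienone may form the iminium slowly, or the catalyst may give insufficient enantiocontrol. The fallback sets out from 11 and comes back at 12. Weitz–Scheffer epoxidation with t-BuOOH and DBU (CH2Cl2, 0 °C), known chemistry under the same substrate control, gives the racemic anti epoxide. That is 12 together with its mirror image (1R,5R,6S)-5-{[tert-butyl(dimethyl)silyl]oxy}-5-[(trimethylsilyl)ethynyl]-7-oxabicyclo[4.1.0]hept-3-en-2-one F1. The two are parted by preparative supercritical-fluid chromatography on an amylose tris(3,5-dimethylphenylcarbamate) phase, and 12 goes on into step 6. This fallback rests on the same anti-to-silyloxy facial preference as the main step.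

Step 13 (proposed new ring contraction). The exocyclic dienoyl group might migrate in place of the ring acyl carbon, giving a 6-acylpiperidine-2,5-dione. The fallback sets out from 19 (as its chloride 21) and comes back at 24, using known chemistry only. Cyclopentane-1,3-dione F3 is nitrosated (NaNO2, aq. HCl, 0 °C) to 2-(hydroxyimino)cyclopentane-1,3-dione F4. This is hydrogenated (H2, Pd/C, HCl, EtOH) to 2-amino-3-hydroxycyclopent-2-en-1-one hydrochloride F5. F5 is N-acylated with 21 (Et3N, CH2Cl2/DMF, 0 °C) to give 24.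

Step 9 (hydrostannation). The palladium hydride could reduce the enone or the epoxy ketone, or tin could go to the internal carbon. The fallback sets out from 15 and comes back at 25 without tin. Semihydrogenation of the alkyne (H2, Pd/CaCO3 poisoned with Pb(OAc)2, quinoline, EtOAc) gives (2E,4R)-N-[(1S,5R,6R)-5-ethenyl-5-hydroxy-2-oxo-7-oxabicyclo[4.1.0]hept-3-en-3-yl]-2,4-dimethyloct-2-enamide F2. Heck coupling of F2 with 24 (Pd(OAc)2, Bu4NCl, NaHCO3, DMF, 40 °C) then gives 25 directly; a tertiary allylic alcohol cannot form a ketone by β-hydride elimination, so the (E)-alkene results.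

**Further compounds**

F1 | step 5 | (1R,5R,6S)-5-{[tert-butyl(dimethyl)silyl]oxy}-5-[(trimethylsilyl)ethynyl]-7-oxabicyclo[4.1.0]hept-3-en-2-one | C1=C[C@@](O[Si](C)(C)C(C)(C)C)(C#C[Si](C)(C)C)[C@H]2O[C@H]2C1=O
F2 | step 9 | (2E,4R)-N-[(1S,5R,6R)-5-ethenyl-5-hydroxy-2-oxo-7-oxabicyclo[4.1.0]hept-3-en-3-yl]-2,4-dimethyloct-2-enamide | CCCC[C@@H](C)/C=C(\C)C(=O)NC1=C[C@](O)(C=C)[C@@H]2O[C@@H]2C1=O
F3 | step 13 | cyclopentane-1,3-dione | O=C1CCC(=O)C1
F4 | step 13 | 2-(hydroxyimino)cyclopentane-1,3-dione | O=C1CCC(=O)C1=NO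
F5 | step 13 | 2-amino-3-hydroxycyclopent-2-en-1-one hydrochloride | NC1=C(O)CCC1=O.Cl
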